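**Strategy.** Ring B comes from (R)-carvone, whose stereocentre becomes C5 and whose enone is already the 8-methyl-7-en-9-one of the target. Everything rests on closing ring A last through C3–C4 by an Ireland–Claisen ring contraction. The feature exploited is the quaternary C4 of ring A with its oxidised one-carbon branch C19, which lies 1,4 across ring A from C1: C19 is tied to a temporary oxygen on C1 as a δ-lactone that the target lacks. The [3,3] shift of the lactone silyl ketene acetal forms C3–C4, closes ring A, sets C4 with C19 axial and cuts the C1–O tether in one operation. The precursor is a trans-fused 1-vinyl δ-lactone on the carvone ring.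

Key step: step 5

Remark: labdane numbering (C1–C20; C19 is the oxygen-bearing carbon on C4) and α/β descriptors (β = face of the C10 methyl) are used for all intermediates. Compounds drawn without a descriptor at C4 or C10 are epimer mixtures that converge later.

Step 1
Reactants: 1 (R)-(−)-carvone; 2 iodomethane
Product: 4 6-methylcarvone (C10 epimer mixture), via carvone lithium enolate 3 (not isolated)
Conditions: LiN(iPr)2, THF, −78 °C; MeI, −78 → 0 °C
Reagents that add atoms: lithium diisopropylamide, [Li]N(C(C)C)C(C)C (its lithium is in 3 only); iodomethane 2, CI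
Why: Kinetic α′-deprotonation gives the cross-conjugated enolate 3, which is C-methylated by SN2 (enolate alkylation); the C10 configuration formed here is irrelevant because this centre is re-enolised in step 3.

Step 2
Reactants: 4 6-methylcarvone
Product: 6 primary alcohol (C19–OH; C4 and C10 epimers), via B-alkyl-9-BBN adduct 5 (not isolated)
Conditions: 9-BBN (1.1 equiv), THF, 0 °C → rt; then 30% H2O2, pH 7 phosphate buffer, 0 °C → rt
Reagents that add atoms: 9-borabicyclo[3.3.1]nonane, B1C2CCCC1CCC2 (its boron is in 5 only); hydrogen peroxide, OO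
Why: Hydroboration–oxidation: 9-BBN should add anti-Markovnikov to the unhindered 1,1-disubstituted alkene faster than it reduces the doubly flanked conjugated ketone, and the buffered peroxide avoids Weitz–Scheffer epoxidation of the enone; the C4 epimers converge in step 5.

Step 3
Reactants: 6 primary alcohol; 7 acrolein
Product: 9 aldol diol (1R carbinol; 10β-CH3; C1 trans to C4), via dilithium alkoxide enolate 8 (not isolated)
Conditions: LiN(iPr)2 (2.2 equiv), THF, −78 → −20 °C; acrolein, −78 °C; AcOH quench at −78 °C
Reagents that add atoms: lithium diisopropylamide, [Li]N(C(C)C)C(C)C (its lithium is in 8 only); acrolein 7, C=CC=O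
Why: Directed aldol addition (1,2 to acrolein) of the tetrasubstituted lithium enolate 8: the aldehyde enters anti to the C5 substituent, which sets C10 (methyl β, C1 trans to C4), and the Zimmerman–Traxler chair of this cyclic enolate places the new hydroxyl anti to ring carbon C5, which should make the 1R carbinol the main epimer (the minor one is removed by chromatography).

Step 4
Reactants: 9 aldol diol
Product: 10 vinyl δ-lactone (C19(=O)–O–C1; trans-fused to ring B; 1α-vinyl)
Conditions: TEMPO (cat.), PhI(OAc)2, CH2Cl2, rt
Reagents that add atoms: none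
Why: TEMPO/PhI(OAc)2 oxidative lactonisation: the primary alcohol is oxidised chemoselectively to the aldehyde, the C1 hydroxyl closes the six-membered lactol and this is oxidised to the δ-lactone with retention at C1, the hindered secondary allylic alcohol itself being oxidised much more slowly.

Step 5
Reactants: 10 vinyl δ-lactone
Product: 13 9-oxo-11,12,13,14,15,16-hexanorlabda-1,7-dien-19-oic acid (4β-CO2H; 4α-CH3), via silyl ketene acetal 11 (not isolated), via trimethylsilyl ester 12 (not isolated)
Conditions: LiN(iPr)2, Me3SiCl/Et3N (in situ quench), THF, −78 °C; then PhMe, 110 °C (sealed tube); dilute HCl/THF, 0 °C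
Reagents that add atoms: chlorotrimethylsilane, C[Si](C)(C)Cl (its Me3Si group is in 11 and 12 only)
Why: Kinetic enolisation at C4 with in situ silylation gives the endocyclic silyl ketene acetal 11, whose C4=C19–O–C1–C2=C3 array undergoes a concerted suprafacial [3,3]-sigmatropic shift (Ireland–Claisen rearrangement) that forms C3–C4 and breaks C1–O, giving silyl ester 12 and, after hydrolysis, acid 13. The closest known reaction type is the Claisen ring contraction of δ-vinyl δ-lactone silyl ketene acetals to cyclohex-3-enecarboxylic acids. Ring A is closed by this [3,3] shift through the boat-like transition state that the six-membered lactone enforces, the new alkene appearing at C1=C2. C4, the only new stereocentre, is controlled by the tether: the vinyl group is axial on the α face of the lactone, so C3 bonds to the α face of C4 and the former ring carbon C19 is left axial (β, cis to the C10 methyl) with the methyl equatorial, while C5 and C10 are untouched. The step needs deprotonation at C4 in preference to the γ-position C6 of the enone, which carbonyl-directed kinetic deprotonation at −78 °C with internal silyl quench should secure, and it needs the 1R (α-vinyl) lactone, the only epimer whose vinyl group can reach C4. Because the trans ring fusion twists the boat-like transition state, a higher temperature than for monocyclic lactones is expected.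

Step 6
Reactants: 13 dienone acid
Product: 14 9-oxo-11,12,13,14,15,16-hexanorlabd-7-en-19-oic acid
Conditions: H2 (1 atm), RhCl(PPh3)3 (cat.), PhMe/EtOH, rt
Reagents that add atoms: none
Why: Homogeneous hydrogenation with RhCl(PPh3)3 saturates the cis-disubstituted C1=C2 alkene and leaves the trisubstituted conjugated C7=C8 alkene, the same selectivity by which carvone is hydrogenated only at its isopropenyl group.

Step 7
Reactants: 14 enone acid; 15 vinylmagnesium bromide
Product: 16 9β-hydroxy-13,14,15,16-tetranorlabda-7,11-dien-19-oic acid (9α-vinyl)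
Conditions: CH2=CHMgBr (4 equiv), CeCl3, THF, −78 → 0 °C; sat. NH4Cl
Reagents that add atoms: vinylmagnesium bromide 15, C=C[Mg]Br
Why: 1,2-Addition of the vinyl organocerium reagent (Grignard reagent with CeCl3) to the hindered enone carbonyl of the magnesium carboxylate; attack anti to the axial C10 methyl (α face) should give the 9β-hydroxy-9α-vinyl carbinol.

Step 8
Reactants: 16 hydroxy acid
Product: 17 13,14,15,16-tetranorlabda-7,11-diene-9β,19-diol
Conditions: LiAlH4, THF, reflux; aqueous work-up
Reagents that add atoms: none
Why: Hydride reduction of the hindered axial carboxylate to the primary alcohol with LiAlH4; the tertiary alkoxide and the alkenes are inert and no stereocentre is affected.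

Step 9
Reactants: 17 diol; 18 tigloyl chloride
Product: 19 19-tigloyloxy-13,14,15,16-tetranorlabda-7,11-dien-9β-ol
Conditions: pyridine, DMAP (cat.), CH2Cl2, 0 °C → rt
Reagents that add atoms: tigloyl chloride 18, C/C=C(\C)C(=O)Cl
Why: DMAP-catalysed acylation with the acid chloride occurs only at the primary C19 hydroxyl because the tertiary allylic C9 hydroxyl next to quaternary C10 is too hindered; the E alkene of the ester comes unchanged from the reagent.

Step 10
Reactants: 20 but-2-ynoic acid
Product: 21 (Z)-3-iodobut-2-enoic acid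
Conditions: NaI, AcOH, 110 °C
Reagents that add atoms: sodium iodide, [Na+].[I-]
Why: Hydroiodination of the ynoic acid by conjugate addition of iodide and anti protonation gives the Z-β-iodo acid with iodine cis to the carboxyl.

Step 11
Reactants: 21 (Z)-3-iodobut-2-enoic acid; 22 2-(trimethylsilyl)ethanol
Product: 23 2-(trimethylsilyl)ethyl (Z)-3-iodobut-2-enoate
Conditions: DCC, DMAP (cat.), CH2Cl2, 0 °C
Reagents that add atoms: 2-(trimethylsilyl)ethanol 22, C[Si](C)(C)CCO
Why: Steglich esterification under mild conditions keeps the Z vinyl iodide geometry and installs an ester that fluoride can remove at the end.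

Step 12
Reactants: 19 tiglate; 23 iodoenoate
Product: 25 2-(trimethylsilyl)ethyl 9β-hydroxy-19-tigloyloxylabda-7,13Z-dien-15-oate, via B-alkyl-9-BBN borane 24 (not isolated)
Conditions: 9-BBN (3 equiv), THF, 0 °C → rt; then 23, PdCl2(dppf) (cat.), AsPh3, Cs2CO3, DMF/H2O, rt
Reagents that add atoms: 9-borabicyclo[3.3.1]nonane, B1C2CCCC1CCC2 (its boron is in 24 only); iodoenoate 23, C/C(I)=C/C(=O)OCC[Si](C)(C)C
Why: Anti-Markovnikov hydroboration of the only monosubstituted alkene (9-BBN leaves the trisubstituted alkenes and the ester alone) followed by B-alkyl Suzuki–Miyaura coupling, which proceeds with retention at the vinyl iodide, forms C12–C13 and so sets the 13Z geometry.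

Step 13
Reactants: 25 tertiary allylic alcohol
Product: 26 9β-formate of 25
Conditions: HCO2H/Ac2O (acetic formic anhydride formed in situ), pyridine, DMAP (cat.), CH2Cl2, 0 °C → rt
Reagents that add atoms: formic acid, O=CO
Why: Formylation with the small, reactive mixed anhydride should esterify the congested tertiary allylic alcohol with retention at C9 and provides the internal hydride source for step 14.

Step 14
Reactants: 26 allylic formate
Product: 27 2-(trimethylsilyl)ethyl 19-tigloyloxylabda-7,13Z-dien-15-oate (9α-H)
Conditions: Pd(OAc)2 (cat.), n-Bu3P (1 equiv per Pd), 1,4-dioxane, rt → 60 °C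
Reagents that add atoms: none
Why: Palladium-catalysed hydrogenolysis of an allylic formate (Tsuji-type): zerovalent palladium ionises the 9β-formate with inversion so that the metal sits on the α face of the C7–C8–C9 allyl unit, CO2 is lost and hydride passes from palladium to the more substituted terminus C9 on that face, which should give 9α-H (side chain β) together with the C7=C8 alkene.

Step 15
Reactants: 27 silylethyl ester
Product: 28 19-tigloyloxylabda-7,13Z-dien-15-oic acid (target)
Conditions: Bu4NF, THF, 0 °C → rt; AcOH work-up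
Reagents that add atoms: none
Why: Fluoride-induced β-elimination of the 2-(trimethylsilyl)ethyl ester (loss of ethylene and Me3SiF) frees the acid under conditions that should leave the hindered tiglate and the Z-enoate untouched.

**Compound list**

1 | (R)-(−)-carvone, (5R)-2-methyl-5-(prop-1-en-2-yl)cyclohex-2-en-1-one | O=C1C(C)=CC[C@@H](C(C)=C)C1 | starting material
2 | iodomethane | CI | starting material
3 | carvone lithium enolate (cross-conjugated) | [Li]OC1=C[C@H](C(C)=C)CC=C1C | intermediate
4 | 6-methylcarvone, (5R)-2,6-dimethyl-5-(prop-1-en-2-yl)cyclohex-2-en-1-one (C10 epimers) | O=C1C(C)=CC[C@@H](C(C)=C)C1C | intermediate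
5 | B-alkyl-9-BBN adduct of 4 (boron on C19) | O=C1C(C)=CC[C@@H](C(C)CB2C3CCCC2CCC3)C1C | intermediate
6 | 5-(1-hydroxypropan-2-yl)-2,6-dimethylcyclohex-2-en-1-one (ring stereocentre as in 1; C4 and C10 epimers) | O=C1C(C)=CC[C@@H](C(C)CO)C1C | intermediate
7 | acrolein | C=CC=O | starting material
8 | dilithium alkoxide enolate of 6 | [Li]OCC(C)[C@@H]1CC=C(C)C(O[Li])=C1C | intermediate
9 | aldol diol, (5S,6R)-6-[(1R)-1-hydroxyprop-2-en-1-yl]-5-(1-hydroxypropan-2-yl)-2,6-dimethylcyclohex-2-en-1-one (C4 epimers) | OCC(C)[C@@H]1CC=C(C)C(=O)[C@@]1(C)[C@H](O)C=C | intermediate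
10 | vinyl δ-lactone, (1R,4aS,8aR)-1-ethenyl-4,7,8a-trimethyl-4,4a,5,8a-tetrahydro-1H-isochromene-3,8-dione (C4 epimers) | O=C1C(C)[C@@H]2CC=C(C)C(=O)[C@@]2(C)[C@@H](C=C)O1 | intermediate
11 | trimethylsilyl ketene acetal of 10 | C[Si](C)(C)OC1=C(C)[C@@H]2CC=C(C)C(=O)[C@@]2(C)[C@@H](C=C)O1 | intermediate
12 | trimethylsilyl ester of 13 | C[Si](C)(C)OC(=O)[C@@]1(C)CC=C[C@]2(C)C(=O)C(C)=CC[C@@H]12 | intermediate
13 | 9-oxo-11,12,13,14,15,16-hexanorlabda-1,7-dien-19-oic acid (4β-CO2H, 4α-CH3, 5α-H, 10β-CH3) | OC(=O)[C@@]1(C)CC=C[C@]2(C)C(=O)C(C)=CC[C@@H]12 | intermediate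
14 | 9-oxo-11,12,13,14,15,16-hexanorlabd-7-en-19-oic acid | OC(=O)[C@@]1(C)CCC[C@]2(C)C(=O)C(C)=CC[C@@H]12 | intermediate
15 | vinylmagnesium bromide | C=C[Mg]Br | starting material
16 | 9β-hydroxy-13,14,15,16-tetranorlabda-7,11-dien-19-oic acid (9α-vinyl) | OC(=O)[C@@]1(C)CCC[C@]2(C)[C@](O)(C=C)C(C)=CC[C@@H]12 | intermediate
17 | 13,14,15,16-tetranorlabda-7,11-diene-9β,19-diol | OC[C@@]1(C)CCC[C@]2(C)[C@](O)(C=C)C(C)=CC[C@@H]12 | intermediate
18 | tigloyl chloride, (E)-2-methylbut-2-enoyl chloride | C/C=C(\C)C(=O)Cl | starting material
19 | 19-tigloyloxy-13,14,15,16-tetranorlabda-7,11-dien-9β-ol | C/C=C(\C)C(=O)OC[C@@]1(C)CCC[C@]2(C)[C@](O)(C=C)C(C)=CC[C@@H]12 | intermediate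
20 | but-2-ynoic acid | CC#CC(=O)O | starting material
21 | (Z)-3-iodobut-2-enoic acid | C/C(I)=C/C(=O)O | intermediate
22 | 2-(trimethylsilyl)ethanol | C[Si](C)(C)CCO | starting material
23 | 2-(trimethylsilyl)ethyl (Z)-3-iodobut-2-enoate | C/C(I)=C/C(=O)OCC[Si](C)(C)C | intermediate
24 | B-alkyl-9-BBN borane from 19 (boron on C12) | C/C=C(\C)C(=O)OC[C@@]1(C)CCC[C@]2(C)[C@](O)(CCB3C4CCCC3CCC4)C(C)=CC[C@@H]12 | intermediate
25 | 2-(trimethylsilyl)ethyl 9β-hydroxy-19-tigloyloxylabda-7,13Z-dien-15-oate | C/C=C(\C)C(=O)OC[C@@]1(C)CCC[C@]2(C)[C@](O)(CC/C(C)=C\C(=O)OCC[Si](C)(C)C)C(C)=CC[C@@H]12 | intermediate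
26 | 9β-formate of 25 | C/C=C(\C)C(=O)OC[C@@]1(C)CCC[C@]2(C)[C@](OC=O)(CC/C(C)=C\C(=O)OCC[Si](C)(C)C)C(C)=CC[C@@H]12 | intermediate
27 | 2-(trimethylsilyl)ethyl 19-tigloyloxylabda-7,13Z-dien-15-oate | C/C=C(\C)C(=O)OC[C@@]1(C)CCC[C@]2(C)[C@@H](CC/C(C)=C\C(=O)OCC[Si](C)(C)C)C(C)=CC[C@@H]12 | intermediate
28 | 19-tigloyloxylabda-7,13Z-dien-15-oic acid (4S,5R,9S,10R) | C/C=C(\C)C(=O)OC[C@@]1(C)CCC[C@]2(C)[C@@H](CC/C(C)=C\C(=O)O)C(C)=CC[C@@H]12 | target

**Step count.** Total: 15 steps. Longest linear sequence: 13 steps (steps 1–9 and 12–15 from 1); steps 10–11 make the side-chain partner 23.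

**Steps most likely to fail**

Step 5. The trans ring fusion forces the boat-like transition state of the [3,3] shift to twist, so the rearrangement may be slower than desilylation or decomposition of ketene acetal 11, and γ-deprotonation of the enone at C6 may compete with enolisation at C4. The fallback gives up the lactone template and closes ring A by ring-closing metathesis after an unconstrained Ireland–Claisen rearrangement. It sets out from alcohol 6: CrO3/H2SO4 in acetone gives the keto acid F1, and allyl bromide/K2CO3 in DMF gives its allyl ester F2. LiN(iPr)2 then acetaldehyde gives the C10 aldol F3 (electrophile anti to the C5 substituent), which Martin sulfurane Ph2S[OC(CF3)2Ph]2 dehydrates to the 10-vinyl enone F4. LiN(iPr)2/Me3SiCl at −78 °C followed by warming gives, through a chair-like Ireland–Claisen rearrangement, the 4-allyl acid F5 as a pair of C4 epimers. The second-generation Grubbs catalyst (CH2Cl2, 40 °C) then joins C1 to C2 and the route is rejoined at 13 after separation from its C4 epimer.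

Step 14. The congested allylpalladium intermediate may lose a β-hydrogen to give dienes or accept hydride at C7 instead of C9, and the facial outcome depends on α-selective vinyl addition in step 7 and on complete formylation in step 13. The fallback sets out from tertiary allylic alcohol 25 and does not depend on the C9 configuration of 25. Pyridinium chlorochromate [C5H5NH][CrO3Cl] in CH2Cl2 (oxidative 1,3-transposition) gives the 8-en-7-one F6. NaBH4/CeCl3·7H2O in MeOH at −78 °C (Luche reduction, axial hydride) gives the 7β-allylic alcohol F7. 2-Nitrobenzenesulfonylhydrazide, PPh3 and diethyl azodicarboxylate (THF, −30 °C → rt) invert C7 in a Mitsunobu reaction; the 7α-allylic diazene loses N2 by retro-ene shift, placing hydrogen on the α face of C9 and the alkene at C7=C8. The route is rejoined at 27.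

Step 3. Control at C1 by the Zimmerman–Traxler chair may be weak for a small aldehyde, the lithium alkoxide may start polymerisation of acrolein, and the aldolate may revert by retro-aldol cleavage. The fallback replaces substrate control at C1 by reagent control. It sets out from 9 as its C1 epimer mixture: MnO2 in CH2Cl2 oxidises only the allylic C1 hydroxyl to the vinyl ketone F8. (S)-2-Methyl-CBS-oxazaborolidine with catecholborane (PhMe, −78 °C; quaternary C10 as the large group) reduces this ketone in preference to the hindered ring enone and should return the single 1R epimer of 9.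

Further compounds
F1 | step 5 | keto acid, 2-(2,4-dimethyl-3-oxocyclohex-4-en-1-yl)propanoic acid (ring stereocentre as in 1) | OC(=O)C(C)[C@@H]1CC=C(C)C(=O)C1C
F2 | step 5 | allyl ester of F1 | C=CCOC(=O)C(C)[C@@H]1CC=C(C)C(=O)C1C
F3 | step 5 | 10-(1-hydroxyethyl) aldol of F2 (10β-CH3) | C=CCOC(=O)C(C)[C@@H]1CC=C(C)C(=O)[C@@]1(C)C(C)O
F4 | step 5 | 10-vinyl enone allyl ester | C=CCOC(=O)C(C)[C@@H]1CC=C(C)C(=O)[C@@]1(C)C=C
F5 | step 5 | 4-allyl-4-methyl acid (C4 epimers) | OC(=O)C(C)(CC=C)[C@@H]1CC=C(C)C(=O)[C@@]1(C)C=C
F6 | step 14 | 2-(trimethylsilyl)ethyl 7-oxo-19-tigloyloxylabda-8,13Z-dien-15-oate | C/C=C(\C)C(=O)OC[C@@]1(C)CCC[C@]2(C)C(CC/C(C)=C\C(=O)OCC[Si](C)(C)C)=C(C)C(=O)C[C@@H]12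
F7 | step 14 | 2-(trimethylsilyl)ethyl 7β-hydroxy-19-tigloyloxylabda-8,13Z-dien-15-oate | C/C=C(\C)C(=O)OC[C@@]1(C)CCC[C@]2(C)C(CC/C(C)=C\C(=O)OCC[Si](C)(C)C)=C(C)[C@@H](O)C[C@@H]12
F8 | step 3 | C1 vinyl ketone with free C19 hydroxyl | OCC(C)[C@@H]1CC=C(C)C(=O)[C@@]1(C)C(=O)C=C
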